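Atom labels follow the alkaloid numbering defined in the first sentence of "The problem".

## The problem

Alkaloid numbering is used: ring A is the azepine (N4, C5, C6, C7, C8, C9, C9a), ring B the pyrrole (C1, C2, C3, N4, C9a), ring C the carbocycle (C1, C9a, C9, C10, C11, C12), ring D the fused lactone (C11, O, C14, C13, C12) and ring E the pendant lactone (C18, C19, C20, C21, O) on C3; C16–C17 is the ethyl group on C10, and C15 and C22 are the methyl groups on C13 and C20. Rings A, B and C all share C9a. The pyrrole is therefore substituted at N4, C9a, C1 and C3, and a synthesis that starts from a pyrrole must form a bond at the β-carbon C1 while the more reactive α-carbon C3 is free or blocked. Rings C and D carry five contiguous stereocentres (9R, 10R, 11R, 12S, 13S): in the half-chair of ring C the three carbon substituents (C8 on C9, ethyl on C10, C13 on C12) are equatorial, whereas the C11–O bond is axial and cis to both neighbours. The C15 methyl group lies on the concave face of the cis-fused C/D bicycle, syn to C1, which should be the less stable position, so enolate methylation (convex face) or any late equilibration at C13 gives the wrong epimer. C18 (S) and C20 (S) of the cis-disubstituted ring E are cut off from the core by the flat pyrrole, so no core stereocentre can control them. The pyrrole does not tolerate oxidants or strong acid, the C18–O bond is a pyrrol-2-ylcarbinyl ester that can ionize to an azafulvenium ion and lose its configuration, and C13 and C20 are at risk with base. The plan rests on one feature: the two heteroatom-bearing carbons of ring C, C9a (bonded to N4) and C11 (bonded to O), are para to each other, so ring C is a masked p-benzoquinone in which a carbonyl at C9a makes C10 and C12 acceptor sites and C9 and C1 donor sites, the polarity that the ethyl group, the C5–C8 chain and the C2–C3 unit require. A C9a carbonyl flanked by an alkyne C2≡C3 on C1 and by a nitrogen tethered to C9 holds all atoms of rings A and B, and once ring B is aromatic the C11 carbonyl is a 2-tetralone-type ketone that enolizes towards C12 and lets C10 and C12 settle equatorial.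

## Retrosynthesis

**Ring D (O–C14 and C11–H).** 26 is opened at the acyl–oxygen bond of ring D and C11 is taken back to the ketone, which leads through alkoxide 25 to keto ester 24. This cut is preferred to C12–C13 or C13–C15 at the lactone stage for two reasons. An axial C11–O bond flanked by two equatorial groups is the signature of equatorial hydride attack on a 2,6-disubstituted cyclohexanone. In 24 both α-carbons C10 and C12 can epimerize, so any mixture can be funnelled into the all-equatorial array. One ring and one stereocentre are removed and two more stereocentres become self-correcting. The forward step needs a bulky hydride that takes the ketone and spares both ester groups, and an alkoxide that closes ring D before base reaches C13.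

**C12–C13.** 24 is cut between the ring and the propionate unit into ketone 21 and triflate 22. Cutting C13–C15 instead would put the methyl group on the convex face, and setting C13 by protonation would need a strong base that also attacks C20. An SN2 reaction at C13 takes the configuration from the chiral pool with inversion and does not depend on the shape of the bicycle. 21 has no ring D atoms and two stereocentres fewer. The forward step needs enolization of 21 (enolate 23) towards C12 only, which conjugation with ring B and the CH2/CH difference provide. It also needs C- rather than O-alkylation and a base that leaves ring E alone.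

**C11 carbonyl group.** 21 comes from dimethyl ketal 20. Before ring B is aromatic, a free C11 ketone beside the C9a carbonyl would make all four α-carbons of ring C epimerizable, with racemization as the end point, and would open the way to a hydroquinone. With the ketal the stereochemical information is relayed: C10 is fixed while C9 is labile, and C9 is fixed from the moment C10 becomes labile. The forward step is a hydrolysis mild enough for the C18–O bond.

**Rings A and B (N4–C9a, N4–C3, plus H on C12 and C2): the key cut.** Cutting both bonds from N4 to ring carbons unravels two rings at once and leads, through azadiene 19 and iminophosphorane 18, to the monocyclic azido enynone 17.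
- The neighbouring cut N4–C5 (N-alkylation) closes only ring A and needs the pyrrole beforehand.
- Cuts at C1–C2 and C3–N4 in the sense of a 1,4-dicarbonyl condensation would place a ketone at C3 next to C18, which would then epimerize.
- 17 has one carbocycle and two core stereocentres.
- The forward reaction must close a seven-membered imine, make N4 attack C3, deliver one hydride to C12 and one proton to C2, spare the ketal and ring E, and keep C9 trans to C10.

**C1–C2.** The sp2–sp cut splits 17 (made from chloride 16) into iodoenone 15 and alkyne 7, two enantiopure fragments of similar size. The remote relation between core and ring E is thus solved by convergence, not by induction. A cut at C3–C18 would need a nucleophilic pyrrole and an aldehyde-level electrophile, which tends to react twice. The nitrogen is introduced only after the coupling (16 to 17), because an azide is incompatible with a copper acetylide and with phosphine ligands.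

**C9–C8 and C10–C16.** 15 comes from enone 14 by α-iodination. 14 comes from enone 11 (dienolate 13) and 12, and 11 from quinone monoketal 8 and diethylzinc 9 (zinc enolate 10). Both bonds follow the natural polarity of the C9a carbonyl. The achiral, symmetric 8 is desymmetrized by one catalytic step that sets C10, and C9 follows by trans alkylation. The second enone arm of 8 is kept for the iodination and later accepts the hydride at C12.

**Ring E.** 7 comes from silylalkyne 6, formed through hydroxy ester 5 from ynone 4, and 4 from diester 1 and alkyne 2 (acetylide 3). C20 is bought with 1. C18 is set by reagent control on the flat ynone, which is more reliable than 1,3-induction. The forward steps need selection of the unbranched ester of 1 and a reduction that leaves the alkyne untouched.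

## Roads not taken

Alternative 1: the most obvious plan starts from the pyrrole and cuts C1–C12. A 9-substituted pyrrolo[1,2-a]azepine carrying the C10–C14 butenolide, A1, would be closed by an acid-induced 6-exo-trig Friedel–Crafts/Michael addition of C1 to C12 (the presumed biosynthetic closure of ring C). This gives the tetracyclic core A2, with protonation of C13 from the convex face. Ring E would then be built on C3 by Vilsmeier formylation, enantioselective 2-(alkoxycarbonyl)allylation and hydrogenation. The closure is attractive, but it moves the difficulty into A1: C9, C10 and C11 must be set as an open-chain triad with no ring to help, including the ethyl/oxygen relation that no equilibrium corrects. During the closure the free α-carbon C3 is a better nucleophile than C1 and invites intermolecular attack. Ring E costs three or four linear steps on the most advanced material and ends with a hydrogenation next to the hydrogenolysis-prone C18–O bond. The chosen plan sets C10 to C12 on the ring under equilibrium control and brings ring E in as a finished fragment.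

Alternative 2: cut C9–C10 and C11–C12 in the Diels–Alder sense. Enal A3, under trienamine catalysis with a chiral secondary amine, would give a pyrrole-2,3-quinodimethane (diene C9=C9a–C1=C12). This diene adds a four-carbon nitroalkene to give nitro aldehyde A4, and a Nef reaction would then give a C11 ketone. Four stereocentres arise at once. However, ring A ties C8 to the outside position on C9 and the enamine chain takes the outside position on C12, so suprafacial addition places C8 and C13 cis, whereas 26 has them trans. C12 would have to be inverted through the C11 ketone, so the plan reaches the ketone hub of the chosen route by a longer way and discards three of the four new centres. A3 also needs a formyl-derived group at the β-carbon C1 of a pyrrole whose α-carbon C3 is free. C15, the oxidation of C14 beside a pyrrole, and all of ring E would still remain.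

Alternative 3: cut C11–C12, C13–C14 and C14–O at once. Ynal A5 would undergo a hetero-Pauson–Khand reaction (alkyne, aldehyde, CO) to butenolide A6, and hydrogenation of C12=C13 from the face of H11 would set C12 and C13. Two rings form in one step, but ring D of A6 is planar and conjugated with ring B, so the C11–O bond is forced pseudo-equatorial on ring C. With oxygen cis to the ethyl group, this pushes the ethyl group and C8 into a trans-diaxial arrangement. The closure should therefore prefer the C11 epimer, helped by easy epimerization of the aldehyde at C10. The C12=C13 bond of A6 is a tetrasubstituted vinylogous carbamate (N4–C9a=C1–C12=C13–C14=O) that should resist hydrogenation under conditions that spare a pyrrolylcarbinyl C–O bond. The chosen plan keeps C12 sp3 and lets oxygen enter axially.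

Key step: step 9

Assumption: the (S,R,R)-phosphoramidite is taken to deliver the ethyl group in the same spatial sense as it does with cyclohex-2-enone, which corresponds to (R)-11; should the sense be opposite, the enantiomeric ligand is used.

## Steps

Step 1
Reactants: 1 dimethyl (2S)-2-methylbutanedioate; 2 ethynyl(trimethyl)silane
Product: 4 methyl (2S)-2-methyl-4-oxo-6-(trimethylsilyl)hex-5-ynoate, via lithium (trimethylsilyl)acetylide 3 (not isolated)
Conditions: 2, n-BuLi, THF, −78 °C; BF3·OEt2; then 1, −78 °C; aq NH4Cl
Reagents that add atoms: ethynyl(trimethyl)silane (2) C#C[Si](C)(C)C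
Why: Boron trifluoride-promoted addition of a lithium acetylide to an ester stops at the ynone because the tetrahedral adduct survives until the quench. The acetylide should choose the unbranched C18 ester over the α-branched C21 ester on steric grounds. C20 comes unchanged from the chiral pool.

Step 2
Reactants: 4 methyl (2S)-2-methyl-4-oxo-6-(trimethylsilyl)hex-5-ynoate
Product: 6 (3S,5S)-3-methyl-5-[(trimethylsilyl)ethynyl]oxolan-2-one, via hydroxy ester 5 (not isolated)
Conditions: Ru[(S,S)-TsDPEN](p-cymene) (1 mol %), i-PrOH, rt; then PPTS (cat.), toluene, 50 °C
Reagents that add atoms: none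
Why: Asymmetric transfer hydrogenation of an alkynyl ketone. The (S,S) catalyst is known to give (S)-propargylic alcohols, so C18 is set by reagent control and the alkyne is not touched. The γ-hydroxy ester then closes to the cis-lactone under mild acid.

Step 3
Reactants: 6 (3S,5S)-3-methyl-5-[(trimethylsilyl)ethynyl]oxolan-2-one
Product: 7 (3S,5S)-5-ethynyl-3-methyloxolan-2-one
Conditions: Bu4NF, AcOH, THF, 0 °C
Reagents that add atoms: none
Why: Fluoride-induced protodesilylation of an alkynylsilane. The acetic acid buffer keeps the medium from epimerizing C20 or opening the lactone.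

Step 4
Reactants: 8 4,4-dimethoxycyclohexa-2,5-dien-1-one; 9 diethylzinc
Product: 11 (5R)-5-ethyl-4,4-dimethoxycyclohex-2-en-1-one, via ethylzinc enolate 10 (not isolated)
Conditions: Cu(OTf)2 (2 mol %), (S)-BINOL-derived phosphoramidite of bis[(R)-1-phenylethyl]amine (4 mol %), toluene, −25 °C; aq NH4Cl
Reagents that add atoms: diethylzinc (9) CC[Zn]CC
Why: Copper/phosphoramidite-catalysed enantioselective conjugate addition of a dialkylzinc to a cyclohexadienone monoketal, a desymmetrization of the two homotopic enone arms in which the ligand sets C10. The zinc enolate 10 is not an acceptor, so the second arm survives.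

Step 5
Reactants: 11 (5R)-5-ethyl-4,4-dimethoxycyclohex-2-en-1-one; 12 1-chloro-4-iodobutane
Product: 14 (5R,6R)-6-(4-chlorobutyl)-5-ethyl-4,4-dimethoxycyclohex-2-en-1-one, via lithium dienolate 13 (not isolated)
Conditions: LiN(i-Pr)2, THF, −78 °C; DMPU, 12, −78 → −20 °C
Reagents that add atoms: 1-chloro-4-iodobutane (12) ClCCCCI
Why: Kinetic α'-deprotonation gives the cross-conjugated dienolate, the only enolate available. The iodide end of 12 alkylates it anti to the neighbouring ethyl group, which sets C9 trans to C10. The trans isomer should also be the more stable one, so any cis isomer can be corrected with mild base.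

Step 6
Reactants: 14 (5R,6R)-6-(4-chlorobutyl)-5-ethyl-4,4-dimethoxycyclohex-2-en-1-one
Product: 15 (5R,6R)-6-(4-chlorobutyl)-5-ethyl-2-iodo-4,4-dimethoxycyclohex-2-en-1-one
Conditions: I2, pyridine–CH2Cl2 (1:1), 0 °C → rt
Reagents that add atoms: iodine II
Why: α-Iodination of an enone by conjugate addition of pyridine, iodination of the enolate and elimination, a sequence that works on 4,4-disubstituted cyclohexenones. The medium is basic, so the acid-sensitive allylic ketal is not ionized.

Step 7
Reactants: 15 (5R,6R)-6-(4-chlorobutyl)-5-ethyl-2-iodo-4,4-dimethoxycyclohex-2-en-1-one; 7 (3S,5S)-5-ethynyl-3-methyloxolan-2-one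
Product: 16 (5R,6R)-6-(4-chlorobutyl)-5-ethyl-4,4-dimethoxy-2-{[(2S,4S)-4-methyl-5-oxooxolan-2-yl]ethynyl}cyclohex-2-en-1-one
Conditions: PdCl2(PPh3)2 (5 mol %), CuI (10 mol %), i-Pr2NH, THF, 0 °C → rt
Reagents that add atoms: none
Why: Sonogashira coupling of an α-iodoenone, which is fast at or below room temperature and joins the two enantiopure fragments at C1–C2. The chain still ends in chloride because an azide would cycloadd to 7 under copper catalysis and be reduced by the phosphine ligand.

Step 8
Reactants: 16 (5R,6R)-6-(4-chlorobutyl)-5-ethyl-4,4-dimethoxy-2-{[(2S,4S)-4-methyl-5-oxooxolan-2-yl]ethynyl}cyclohex-2-en-1-one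
Product: 17 (5R,6R)-6-(4-azidobutyl)-5-ethyl-4,4-dimethoxy-2-{[(2S,4S)-4-methyl-5-oxooxolan-2-yl]ethynyl}cyclohex-2-en-1-one
Conditions: NaN3, NaI (cat.), DMF, 50 °C
Reagents that add atoms: sodium azide [Na+].[N-]=[N+]=[N-]
Why: SN2 displacement of a primary chloride with iodide catalysis. Conjugate addition of azide to the enone is reversible, and a cycloaddition of the tethered azide to the alkyne or alkene would need a nine-membered or larger ring.

Step 9
Reactants: 17 (5R,6R)-6-(4-azidobutyl)-5-ethyl-4,4-dimethoxy-2-{[(2S,4S)-4-methyl-5-oxooxolan-2-yl]ethynyl}cyclohex-2-en-1-one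
Product: 20 tricyclic pyrrole ketal (rings A/B/C closed; 9R 10R; dimethyl ketal at C11; CH2 at C12; CH at C2; ring E 18S 20S on C3), via iminophosphorane 18 (not isolated), via bicyclic 1-azadiene 19 (not isolated)
Conditions: PPh3 (1.05 equiv), toluene, rt → 90 °C; cool to rt; diethyl 2,6-dimethyl-1,4-dihydropyridine-3,5-dicarboxylate (1.2 equiv), (Ph3P)AuNTf2 (5 mol %), 4 Å MS, rt, dark
Reagents that add atoms: none
Why: Proposed new method: the Staudinger reaction of the azide and the intramolecular aza-Wittig reaction with the C9a ketone (both known) close ring A by attack of N4 on the carbonyl carbon through a seven-membered cyclic transition state and give the 2-alkynyl-1-azadiene 19, in which ring A holds the N4 lone pair syn to C1 and so aims it at the alkyne. Monovalent gold then activates C2≡C3, N4 attacks C3 in a 5-endo-dig closure of ring B, the positive charge of the resulting pyrrolium ion is relayed to C12 (a pyrrol-3-ylcarbenium ion), hydride transfer from the dihydropyridine to C12 makes ring B aromatic, and the pyridinium ion left behind protonates the C2–Au bond, so the reductant supplies exactly the hydride and the proton that the equation needs. The closest known reaction type is the gold-catalysed cyclization of 2-(1-alkynyl)-2-alken-1-ones with external nucleophiles to furans; new are the imine nitrogen in place of the carbonyl oxygen and hydride as the nucleophile, each supported separately by the 2-alkynylaniline-to-indole cyclization and by dihydropyridine reductions of iminium and heteroarylcarbenium ions that run beside gold catalysts. The other order of events (1,4-hydride transfer to the protonated azadiene, then 5-endo-dig hydroamination of the 2-alkynyl enamine) ends in the same product. No stereocentre is created: C10, C18 and C20 are spectators, and C9, which can epimerize through the enamine tautomer of 19, is held trans to the fixed C10 ethyl group until aromatization makes it configurationally stable. The step needs N- over O-cyclization (secured by finishing the aza-Wittig stage before gold is added), 1,4- over 1,2-hydride delivery (after cyclization C12 is the only electrophilic carbon) and an inert propargylic C18–O bond (the lactone is locked in the s-trans ester geometry, so its carbonyl oxygen cannot reach the alkyne for an acyloxy shift).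

Step 10
Reactants: 20 tricyclic pyrrole ketal
Product: 21 tricyclic C11 ketone (rings A/B/C; 9R 10R; C11=O; CH2 at C12; ring E 18S 20S on C3)
Conditions: PPTS (10 mol %), acetone–H2O (20:1), 0 °C → rt, argon
Reagents that add atoms: water O
Why: Acid-catalysed hydrolysis of a dimethyl ketal, which should be much faster than ionization of the C18–O ester at this acidity. C9 can no longer epimerize, and C10, now α to the ketone, stays trans-diequatorial to C8.

Step 11
Reactants: 21 tricyclic C11 ketone; 22 ethyl (2S)-2-{[(trifluoromethyl)sulfonyl]oxy}propanoate
Product: 24 keto ester (21 bearing at C12 an equatorial (1S)-1-ethoxycarbonylethyl group; 9R 10R 12S 13S 18S 20S), via lithium enolate 23 (not isolated)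
Conditions: LiN(SiMe3)2 (1.05 equiv), THF, −78 °C; 22, −78 → −30 °C; then DBU (0.2 equiv), toluene, rt, argon
Reagents that add atoms: ethyl (2S)-2-{[(trifluoromethyl)sulfonyl]oxy}propanoate (22) C[C@H](OS(=O)(=O)C(F)(F)F)C(=O)OCC
Why: As in a 2-tetralone, the ketone enolizes towards the CH2 group C12 that is conjugated with ring B, and it is far more acidic than ring E, so one equivalent of base is selective. SN2 alkylation of the enolate with the lactate-derived triflate goes with inversion and sets 13S from the chiral pool. DBU then equilibrates C12 (and C10) through the enol into the all-equatorial isomer without touching C13 or C20.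

Step 12
Reactants: 24 keto ester
Product: 26 bisdehydroneotuberostemonine, via lithium alkoxide 25 (not isolated)
Conditions: LiBH(s-Bu)3, THF, −78 → −20 °C; aq NH4Cl
Reagents that add atoms: none
Why: A bulky trialkylborohydride attacks a cyclohexanone with two equatorial α-substituents from the equatorial side and gives the axial alkoxide (11R), cis to the ethyl group and to C13. This alkoxide closes the cis-fused ring D on the ethyl ester on warming. Ketone reduction at −78 °C is faster than attack on the ester or on ring E, and the early quench protects C13 and C20 from the ethoxide set free.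

## Compound list

1 | dimethyl (2S)-2-methylbutanedioate | COC(=O)C[C@H](C)C(=O)OC | starting material
2 | ethynyl(trimethyl)silane | C#C[Si](C)(C)C | starting material
3 | lithium (trimethylsilyl)acetylide | [Li+].[C-]#C[Si](C)(C)C | intermediate
4 | methyl (2S)-2-methyl-4-oxo-6-(trimethylsilyl)hex-5-ynoate | C[Si](C)(C)C#CC(=O)C[C@H](C)C(=O)OC | intermediate
5 | methyl (2S,4S)-4-hydroxy-2-methyl-6-(trimethylsilyl)hex-5-ynoate | C[Si](C)(C)C#C[C@@H](O)C[C@H](C)C(=O)OC | intermediate
6 | (3S,5S)-3-methyl-5-[(trimethylsilyl)ethynyl]oxolan-2-one | C[Si](C)(C)C#C[C@@H]1C[C@H](C)C(=O)O1 | intermediate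
7 | (3S,5S)-5-ethynyl-3-methyloxolan-2-one | C#C[C@@H]1C[C@H](C)C(=O)O1 | intermediate
8 | 4,4-dimethoxycyclohexa-2,5-dien-1-one | COC1(OC)C=CC(=O)C=C1 | starting material
9 | diethylzinc | CC[Zn]CC | starting material
10 | ethylzinc enolate of 11 | CC[C@H]1C(OC)(OC)C=CC(O[Zn]CC)=C1 | intermediate
11 | (5R)-5-ethyl-4,4-dimethoxycyclohex-2-en-1-one | CC[C@H]1C(OC)(OC)C=CC(=O)C1 | intermediate
12 | 1-chloro-4-iodobutane | ClCCCCI | starting material
13 | lithium cross-conjugated dienolate of 11 | CC[C@H]1C(OC)(OC)C=CC([O-])=C1.[Li+] | intermediate
14 | (5R,6R)-6-(4-chlorobutyl)-5-ethyl-4,4-dimethoxycyclohex-2-en-1-one | CC[C@H]1C(OC)(OC)C=CC(=O)[C@@H]1CCCCCl | intermediate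
15 | (5R,6R)-6-(4-chlorobutyl)-5-ethyl-2-iodo-4,4-dimethoxycyclohex-2-en-1-one | CC[C@H]1C(OC)(OC)C=C(I)C(=O)[C@@H]1CCCCCl | intermediate
16 | (5R,6R)-6-(4-chlorobutyl)-5-ethyl-4,4-dimethoxy-2-{[(2S,4S)-4-methyl-5-oxooxolan-2-yl]ethynyl}cyclohex-2-en-1-one | CC[C@H]1C(OC)(OC)C=C(C#C[C@@H]2C[C@H](C)C(=O)O2)C(=O)[C@@H]1CCCCCl | intermediate
17 | (5R,6R)-6-(4-azidobutyl)-5-ethyl-4,4-dimethoxy-2-{[(2S,4S)-4-methyl-5-oxooxolan-2-yl]ethynyl}cyclohex-2-en-1-one | CC[C@H]1C(OC)(OC)C=C(C#C[C@@H]2C[C@H](C)C(=O)O2)C(=O)[C@@H]1CCCCN=[N+]=[N-] | intermediate
18 | triphenyliminophosphorane derived from 17 | CC[C@H]1C(OC)(OC)C=C(C#C[C@@H]2C[C@H](C)C(=O)O2)C(=O)[C@@H]1CCCCN=P(c1ccccc1)(c1ccccc1)c1ccccc1 | intermediate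
19 | (5aR,6R)-6-ethyl-7,7-dimethoxy-9-{[(2S,4S)-4-methyl-5-oxooxolan-2-yl]ethynyl}-3,4,5,5a,6,7-hexahydro-2H-1-benzazepine | CC[C@H]1C(OC)(OC)C=C(C#C[C@@H]3C[C@H](C)C(=O)O3)C2=NCCCC[C@H]12 | intermediate
20 | tricyclic pyrrole ketal (rings A/B/C, C11 dimethyl ketal, ring E on C3) | CC[C@H]1C(OC)(OC)Cc2cc([C@@H]3C[C@H](C)C(=O)O3)n3c2[C@@H]1CCCC3 | intermediate
21 | tricyclic C11 ketone | CC[C@H]1C(=O)Cc2cc([C@@H]3C[C@H](C)C(=O)O3)n3c2[C@@H]1CCCC3 | intermediate
22 | ethyl (2S)-2-{[(trifluoromethyl)sulfonyl]oxy}propanoate | C[C@H](OS(=O)(=O)C(F)(F)F)C(=O)OCC | starting material
23 | lithium C11–C12 enolate of 21 | CC[C@H]1C([O-])=Cc2cc([C@@H]3C[C@H](C)C(=O)O3)n3c2[C@@H]1CCCC3.[Li+] | intermediate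
24 | keto ester (C12 bearing the (1S)-1-ethoxycarbonylethyl group) | CC[C@H]1C(=O)[C@@H]([C@H](C)C(=O)OCC)c2cc([C@@H]3C[C@H](C)C(=O)O3)n3c2[C@@H]1CCCC3 | intermediate
25 | lithium alkoxide of the axial (11R)-alcohol | CC[C@H]1[C@@H]([O-])[C@@H]([C@H](C)C(=O)OCC)c2cc([C@@H]3C[C@H](C)C(=O)O3)n3c2[C@@H]1CCCC3.[Li+] | intermediate
26 | bisdehydroneotuberostemonine | CC[C@H]1[C@H]2OC(=O)[C@@H](C)[C@H]2c2cc([C@@H]3C[C@H](C)C(=O)O3)n3c2[C@@H]1CCCC3 | target

## Step count and least certain steps

Total step count: 12. Longest linear sequence: 9 steps (8 to 26, steps 4–12). The branch from 1 (steps 1–3, then 7–12) is equally long.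

**Step 9 (key step, new method).**
- The aza-Wittig closure of a seven-membered imine at a hindered, conjugated ketone may be slow.
- If it is incomplete, gold would trigger O-cyclization of the remaining enynone.
- The imine may be reduced in the 1,2-sense before it cyclizes.
- Heating may cause loss of methanol and aromatization of the azadiene.

The fallback uses known reaction types only and sets out from chloride 16. Its enone is reduced in the 1,4-sense with [(Ph3P)CuH]6 to the α-alkynyl ketone F1 (a mixture at C1, of no consequence). Azide displacement gives the azido ketone F2, and Staudinger/aza-Wittig closure gives the bicyclic 2-alkynyl imine F3, in equilibrium with its enamine. A 5-endo-dig hydroamination with NaAuCl4, the enamine counterpart of the 2-alkynylaniline-to-indole cyclization, rejoins the route at 20.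

**Step 11.** The hard triflate may alkylate the enolate on oxygen, or the enolate may act as a base and eliminate triflic acid from 22, after which Michael addition to the acrylate would build the wrong chain. The fallback gives up the stereospecific substitution for a late stereochemical correction and sets out from 21 (enolate 23). Racemic ethyl 2-iodopropanoate, a soft electrophile, gives the keto ester F4 as a C13 mixture, and reduction as in step 12 gives the lactone F5 as a C13 mixture. LiN(i-Pr)2 (2.2 equiv) forms the bis(lithium enolate) F6, and 2,6-di-tert-butyl-4-methylphenol at −78 °C protonates ring D from the convex face and ring E anti to the pyrrole. These are the faces that give 13S and 20S, and the route is rejoined at 26.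

**Step 10.** Even weak acid may ionize the C18–O bond, with erosion of the configuration at C18 on re-closure. The electron-rich 2-tetralone-type ketone may also autoxidize at C12 or aromatize. The fallback avoids Brønsted acid and sets out from 20. Me3SiOTf with i-Pr2NEt eliminates one methoxy group under amine buffering to give the pyrrole-conjugated enol ether F7. This is protonated at C12 so easily that moist silica gel or a buffer of pH 5–6 hydrolyses it, and the route is rejoined at 21.

**Step 5.** An unactivated primary iodide may react sluggishly with the dienolate, so proton exchange and double alkylation gain ground. The fallback changes the nucleophile class and sets out from 11. Condensation with 1,1-dimethylhydrazine gives the N,N-dimethylhydrazone F8. Its lithiated azaenolate, a much better partner for simple alkyl iodides, is alkylated with 12 to the hydrazone F9, and hydrolysis with aqueous Cu(OAc)2 at neutral pH rejoins the route at 14.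

**Step 12.** The basic hydride may enolize the acidic ketone instead of reducing it, or facial selectivity may suffer because the half-chair is flattened by ring B. The fallback replaces substrate control by catalyst control. A Corey–Bakshi–Shibata reduction of 24 with catecholborane, using the oxazaborolidine enantiomer matched to equatorial delivery, is not basic. It leads through the neutral alcohol corresponding to 25 back to 26, and no new compound arises (F0).

## Further compounds

F1 | step 9 | (5R,6R)-6-(4-chlorobutyl)-5-ethyl-4,4-dimethoxy-2-{[(2S,4S)-4-methyl-5-oxooxolan-2-yl]ethynyl}cyclohexan-1-one (mixture at C2 of the ring) | CC[C@H]1C(OC)(OC)CC(C#C[C@@H]2C[C@H](C)C(=O)O2)C(=O)[C@@H]1CCCCCl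
F2 | step 9 | azido analogue of F1 | CC[C@H]1C(OC)(OC)CC(C#C[C@@H]2C[C@H](C)C(=O)O2)C(=O)[C@@H]1CCCCN=[N+]=[N-]
F3 | step 9 | bicyclic 2-alkynyl imine (8,9-dihydro derivative of 19) | CC[C@H]1C(OC)(OC)CC(C#C[C@@H]3C[C@H](C)C(=O)O3)C2=NCCCC[C@H]12
F4 | step 11 | keto ester 24 as a mixture at C13 | CC[C@H]1C(=O)[C@@H](C(C)C(=O)OCC)c2cc([C@@H]3C[C@H](C)C(=O)O3)n3c2[C@@H]1CCCC3
F5 | step 11 | pentacyclic lactone as a mixture at C13 | CC[C@H]1[C@H]2OC(=O)C(C)[C@H]2c2cc([C@@H]3C[C@H](C)C(=O)O3)n3c2[C@@H]1CCCC3
F6 | step 11 | bis(lithium enolate) of rings D and E | CC[C@H]1[C@H]2OC([O-])=C(C)[C@H]2c2cc([C@@H]3CC(C)=C([O-])O3)n3c2[C@@H]1CCCC3.[Li+].[Li+]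
F7 | step 10 | C11 methyl enol ether (C11=C12) | CC[C@H]1C(OC)=Cc2cc([C@@H]3C[C@H](C)C(=O)O3)n3c2[C@@H]1CCCC3
F8 | step 5 | N,N-dimethylhydrazone of 11 | CC[C@H]1C(OC)(OC)C=CC(=NN(C)C)C1
F9 | step 5 | N,N-dimethylhydrazone of 14 | CC[C@H]1C(OC)(OC)C=CC(=NN(C)C)[C@@H]1CCCCCl
F0 | step 12 | none | none
A1 | alternative 1 | 9-[1-(4-methyl-5-oxo-2,5-dihydrofuran-2-yl)propyl]-6,7,8,9-tetrahydro-5H-pyrrolo[1,2-a]azepine with the C9, C10 and C11 configuration of 26 | CC[C@@H]([C@H]1OC(=O)C(C)=C1)[C@H]1CCCCn2cccc12
A2 | alternative 1 | tetracyclic core (rings A to D of 26, H on C3) | CC[C@H]1[C@H]2OC(=O)[C@@H](C)[C@H]2c2ccn3c2[C@@H]1CCCC3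
A3 | alternative 2 | (E)-3-(6,7,8,9-tetrahydro-5H-pyrrolo[1,2-a]azepin-1-yl)prop-2-enal | O=C/C=C/c1ccn2CCCCCc12
A4 | alternative 2 | nitro aldehyde cycloadduct (C8 and C13 cis, ethyl and nitro trans) | CC[C@H]1[C@H]([N+](=O)[O-])[C@H](CC=O)c2ccn3c2[C@@H]1CCCC3
A5 | alternative 3 | 2-[1-(prop-1-ynyl)-6,7,8,9-tetrahydro-5H-pyrrolo[1,2-a]azepin-9-yl]butanal with the C9 and C10 configuration of 26 | CC[C@@H](C=O)[C@H]1CCCCn2ccc(C#CC)c12
A6 | alternative 3 | tetracyclic C12=C13 butenolide | CC[C@H]1[C@H]2OC(=O)C(C)=C2c2ccn3c2[C@@H]1CCCC3
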